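The route rests on cutting the C2–C3 bond of the cyclohexadiene (ring A, numbered C1–C6, with C1 carrying C7H2OBz, C5 the benzoate carbon and C6 the carbinol carbon). The conjugated C1=C2–C3=C4 diene is the cycloisomer of an acyclic 1,5-enyne, so one gold-catalysed 6-endo-dig closure forms ring A and both ring alkenes at once without touching the stereocentres. The enyne carries a terminal alkyne (C3≡C4), a 2-substituted allyl benzoate (C1=C2, C7) and the threo C5/C6 diol of D-tartaric acid as TES (C5) and TBS (C6) ethers. The silyl pair is later exchanged for the C5 benzoate and the free C6 hydroxyl.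

Key step: step 9

Remark (starting material): dimethyl D-tartrate is used instead of the diethyl ester, so that the methanolic alkyne-forming step cannot exchange the ester alkyl group.
Remark (notation): TBS = tert-butyldimethylsilyl, TES = triethylsilyl, Bz = benzoyl; ring compounds use the C1–C7 numbering above, acyclic intermediates their own chain locants.

Step 1
Reactants: 1 dimethyl D-tartrate [dimethyl (2S,3S)-2,3-dihydroxybutanedioate]; 2 tert-butyldimethylsilyl chloride
Product: 3 dimethyl (2S,3S)-2-[(tert-butyldimethylsilyl)oxy]-3-hydroxybutanedioate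
Conditions: TBSCl (1.05 equiv), imidazole, DMF, 0 °C
Reagents that add atoms: tert-butyldimethylsilyl chloride (2), CC(C)(C)[Si](C)(C)Cl
Why: Silyl ether formation on a C2-symmetric diol, whose two hydroxyls are equivalent, should give a single mono-ether because the bulky first silyl group slows a second silylation, and neither stereocentre is touched.

Step 2
Reactants: 3 dimethyl (2S,3S)-2-[(tert-butyldimethylsilyl)oxy]-3-hydroxybutanedioate
Product: 4 methyl (2S,3R)-2-[(tert-butyldimethylsilyl)oxy]-3,4-dihydroxybutanoate
Conditions: BH3·SMe2, NaBH4 (5 mol %), THF, 0 °C to rt; MeOH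
Reagents that add atoms: none
Why: In this hydroxyl-directed chemoselective ester reduction the free C3 hydroxyl forms an alkoxyborane that delivers hydride only to the ester next to it, so the ester flanked by the silyl ether should survive and the two ends of the tartrate become different without change at either stereocentre.

Step 3
Reactants: 4 methyl (2S,3R)-2-[(tert-butyldimethylsilyl)oxy]-3,4-dihydroxybutanoate; 5 chlorotriethylsilane
Product: 6 methyl (2S,3R)-2-[(tert-butyldimethylsilyl)oxy]-3,4-bis[(triethylsilyl)oxy]butanoate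
Conditions: TESCl (2.3 equiv), imidazole, DMAP (cat.), CH2Cl2, 0 °C to rt
Reagents that add atoms: chlorotriethylsilane (5), CC[Si](Cl)(CC)CC
Why: Routine silyl ether formation on both hydroxyls installs the labile protecting group of the future C5 oxygen and also forestalls lactonisation of the hydroxy ester.

Step 4
Reactants: 6 methyl (2S,3R)-2-[(tert-butyldimethylsilyl)oxy]-3,4-bis[(triethylsilyl)oxy]butanoate
Product: 7 methyl (2S,3S)-2-[(tert-butyldimethylsilyl)oxy]-4-oxo-3-[(triethylsilyl)oxy]butanoate
Conditions: (COCl)2, DMSO, CH2Cl2, −78 to −40 °C; Et3N, −78 to 0 °C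
Reagents that add atoms: none
Why: Swern oxidation applied directly to the bis-TES ether should cleave only the unhindered primary triethylsilyl ether and oxidise that carbon to the aldehyde, leaving the secondary TES and TBS ethers in place, while the cold and brief exposure to Et3N limits epimerisation next to the aldehyde.

Step 5
Reactants: 7 methyl (2S,3S)-2-[(tert-butyldimethylsilyl)oxy]-4-oxo-3-[(triethylsilyl)oxy]butanoate; 8 dimethyl (1-diazo-2-oxopropyl)phosphonate
Product: 9 methyl (2S,3R)-2-[(tert-butyldimethylsilyl)oxy]-3-[(triethylsilyl)oxy]pent-4-ynoate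
Conditions: K2CO3, MeOH, 0 °C to rt
Reagents that add atoms: dimethyl (1-diazo-2-oxopropyl)phosphonate (8), CC(=O)C(=[N+]=[N-])P(=O)(OC)OC
Why: The Seyferth–Gilbert homologation in its Ohira–Bestmann form should turn the aldehyde into the terminal alkyne under mild carbonate conditions that match the methyl ester and do not involve the stereocentres.

Step 6
Reactants: 9 methyl (2S,3R)-2-[(tert-butyldimethylsilyl)oxy]-3-[(triethylsilyl)oxy]pent-4-ynoate; 10 chloroiodomethane
Product: 11 (3S,4R)-3-[(tert-butyldimethylsilyl)oxy]-1-chloro-4-[(triethylsilyl)oxy]hex-5-yn-2-one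
Conditions: ICH2Cl (3 equiv), MeLi·LiBr (3 equiv), THF, −78 °C; aq. NH4Cl, −78 °C
Reagents that add atoms: chloroiodomethane (10), ClCI
Why: In this carbenoid chloromethylation of an ester, chloromethyllithium made in situ adds once because the tetrahedral lithium alkoxide, held by the neighbouring silyloxy oxygen, persists at −78 °C and collapses to the α-chloroketone only on quenching, the excess reagent covering deprotonation of the alkyne C–H.

Step 7
Reactants: 11 (3S,4R)-3-[(tert-butyldimethylsilyl)oxy]-1-chloro-4-[(triethylsilyl)oxy]hex-5-yn-2-one; 12 sodium benzoate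
Product: 13 (3S,4R)-3-[(tert-butyldimethylsilyl)oxy]-2-oxo-4-[(triethylsilyl)oxy]hex-5-yn-1-yl benzoate
Conditions: PhCO2Na, NaI (cat.), DMF, rt
Reagents that add atoms: sodium benzoate (12), [Na+].[O-]C(=O)c1ccccc1
Why: SN2 displacement of the activated α-keto chloride by the weakly basic benzoate ion should be mild enough to leave the adjacent silyloxy stereocentre unepimerised.

Step 8
Reactants: 13 (3S,4R)-3-[(tert-butyldimethylsilyl)oxy]-2-oxo-4-[(triethylsilyl)oxy]hex-5-yn-1-yl benzoate; 14 dibromomethane
Product: 15 (3R,4R)-3-[(tert-butyldimethylsilyl)oxy]-2-methylidene-4-[(triethylsilyl)oxy]hex-5-yn-1-yl benzoate (the 1,5-enyne)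
Conditions: Zn, CH2Br2, TiCl4, THF/CH2Cl2, 0 °C to rt
Reagents that add atoms: dibromomethane (14), BrCBr
Why: The Takai–Lombardo methylenation converts the ketone into the 1,1-disubstituted alkene without base, so the enolisable α-silyloxy centre, the benzoate and the terminal alkyne should be tolerated.

Step 9
Reactants: 15 (3R,4R)-3-[(tert-butyldimethylsilyl)oxy]-2-methylidene-4-[(triethylsilyl)oxy]hex-5-yn-1-yl benzoate
Product: 16 [(5R,6R)-6-[(tert-butyldimethylsilyl)oxy]-5-[(triethylsilyl)oxy]cyclohexa-1,3-dien-1-yl]methyl benzoate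
Conditions: [(2,4-t-Bu2C6H3O)3P]Au(NCPh)SbF6 (3 mol %), 4 Å MS, CH2Cl2, 0 °C to rt
Reagents that add atoms: none
Why: The cationic monovalent gold centre binds the terminal alkyne (C3≡C4) and the CH2 terminus (C2) of the 1,1-disubstituted alkene attacks the terminal alkyne carbon C3, leaving a vinyl–gold bond at C4 and positive charge on the fully substituted C1 (the open form of a cyclopropyl gold carbene); loss of a proton from C2 then creates C1=C2, and protodeauration at C4 leaves C3=C4 and returns the catalyst. The closest known reaction type is the gold- or platinum-catalysed cycloisomerisation of 1,5-enynes bearing a 1,1-disubstituted alkene to cyclohexadienes. Ring A (C1–C6) closes in the 6-endo-dig mode through the single new C2–C3 bond. No stereocentre is formed: C5 and C6 come unchanged from the tartrate, so their threo relationship becomes the trans 5,6-dioxygenation. The step needs six-membered closure in preference to five-membered closures (C1–C3 with cyclopropane retention, or C2–C4), proton loss from C2 and not from C6 or C7, and no migration at the propargylic C5 oxygen; the first should be secured by the 1,1-disubstitution that places the charge on tertiary C1 (supported by the C7 benzoate carbonyl), the second by the conjugation gained with C3=C4, and the third by silyl ethers, which cannot undergo the acyloxy shift of a propargylic ester. The electron-poor phosphite ligand is chosen to push the intermediate towards its open carbocation form, so that proton loss outruns 1,2-hydride shifts from the silyloxy-bearing C5 and C6, and sieves and low temperature protect the acid-sensitive dienyl silyl ether.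

Step 10
Reactants: 16 [(5R,6R)-6-[(tert-butyldimethylsilyl)oxy]-5-[(triethylsilyl)oxy]cyclohexa-1,3-dien-1-yl]methyl benzoate
Product: 17 [(5R,6R)-6-[(tert-butyldimethylsilyl)oxy]-5-hydroxycyclohexa-1,3-dien-1-yl]methyl benzoate
Conditions: PPTS (cat.), MeOH/CH2Cl2, 0 °C
Reagents that add atoms: none
Why: Acid-catalysed methanolysis (selective desilylation) should remove the less hindered triethylsilyl ether well before the TBS ether, the weak acid and low temperature avoiding ionisation of the dienylic C5–O bond.

Step 11
Reactants: 17 [(5R,6R)-6-[(tert-butyldimethylsilyl)oxy]-5-hydroxycyclohexa-1,3-dien-1-yl]methyl benzoate; 18 benzoyl chloride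
Product: 19 [(5R,6R)-5-(benzoyloxy)-6-[(tert-butyldimethylsilyl)oxy]cyclohexa-1,3-dien-1-yl]methyl benzoate
Conditions: BzCl, pyridine, DMAP (cat.), CH2Cl2, 0 °C
Reagents that add atoms: benzoyl chloride (18), O=C(Cl)c1ccccc1
Why: DMAP-catalysed esterification of the only free hydroxyl acylates the C5 oxygen with retention at carbon, the C6 oxygen being blocked as its TBS ether.

Step 12
Reactants: 19 [(5R,6R)-5-(benzoyloxy)-6-[(tert-butyldimethylsilyl)oxy]cyclohexa-1,3-dien-1-yl]methyl benzoate
Product: 20 [(5R,6R)-5-(benzoyloxy)-6-hydroxycyclohexa-1,3-dien-1-yl]methyl benzoate (target)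
Conditions: HF·pyridine, pyridine, THF, 0 °C to rt
Reagents that add atoms: none
Why: Fluoride-mediated silyl ether cleavage under buffered, weakly acidic conditions is chosen because basic fluoride could move the C5 benzoate onto the freed trans C6 hydroxyl and stronger acid could aromatise the diene diol.

Compound list
1 | dimethyl D-tartrate [dimethyl (2S,3S)-2,3-dihydroxybutanedioate] | COC(=O)[C@@H](O)[C@H](O)C(=O)OC | starting material
2 | tert-butyldimethylsilyl chloride | CC(C)(C)[Si](C)(C)Cl | starting material
3 | dimethyl (2S,3S)-2-[(tert-butyldimethylsilyl)oxy]-3-hydroxybutanedioate | COC(=O)[C@@H](O[Si](C)(C)C(C)(C)C)[C@H](O)C(=O)OC | intermediate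
4 | methyl (2S,3R)-2-[(tert-butyldimethylsilyl)oxy]-3,4-dihydroxybutanoate | COC(=O)[C@@H](O[Si](C)(C)C(C)(C)C)[C@H](O)CO | intermediate
5 | chlorotriethylsilane | CC[Si](Cl)(CC)CC | starting material
6 | methyl (2S,3R)-2-[(tert-butyldimethylsilyl)oxy]-3,4-bis[(triethylsilyl)oxy]butanoate | COC(=O)[C@@H](O[Si](C)(C)C(C)(C)C)[C@H](O[Si](CC)(CC)CC)CO[Si](CC)(CC)CC | intermediate
7 | methyl (2S,3S)-2-[(tert-butyldimethylsilyl)oxy]-4-oxo-3-[(triethylsilyl)oxy]butanoate | COC(=O)[C@@H](O[Si](C)(C)C(C)(C)C)[C@H](O[Si](CC)(CC)CC)C=O | intermediate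
8 | dimethyl (1-diazo-2-oxopropyl)phosphonate | CC(=O)C(=[N+]=[N-])P(=O)(OC)OC | starting material
9 | methyl (2S,3R)-2-[(tert-butyldimethylsilyl)oxy]-3-[(triethylsilyl)oxy]pent-4-ynoate | COC(=O)[C@@H](O[Si](C)(C)C(C)(C)C)[C@H](O[Si](CC)(CC)CC)C#C | intermediate
10 | chloroiodomethane | ClCI | starting material
11 | (3S,4R)-3-[(tert-butyldimethylsilyl)oxy]-1-chloro-4-[(triethylsilyl)oxy]hex-5-yn-2-one | ClCC(=O)[C@@H](O[Si](C)(C)C(C)(C)C)[C@H](O[Si](CC)(CC)CC)C#C | intermediate
12 | sodium benzoate | [Na+].[O-]C(=O)c1ccccc1 | starting material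
13 | (3S,4R)-3-[(tert-butyldimethylsilyl)oxy]-2-oxo-4-[(triethylsilyl)oxy]hex-5-yn-1-yl benzoate | O=C(OCC(=O)[C@@H](O[Si](C)(C)C(C)(C)C)[C@H](O[Si](CC)(CC)CC)C#C)c1ccccc1 | intermediate
14 | dibromomethane | BrCBr | starting material
15 | (3R,4R)-3-[(tert-butyldimethylsilyl)oxy]-2-methylidene-4-[(triethylsilyl)oxy]hex-5-yn-1-yl benzoate | C#C[C@@H](O[Si](CC)(CC)CC)[C@H](O[Si](C)(C)C(C)(C)C)C(=C)COC(=O)c1ccccc1 | intermediate
16 | [(5R,6R)-6-[(tert-butyldimethylsilyl)oxy]-5-[(triethylsilyl)oxy]cyclohexa-1,3-dien-1-yl]methyl benzoate | O=C(OCC1=CC=C[C@@H](O[Si](CC)(CC)CC)[C@@H]1O[Si](C)(C)C(C)(C)C)c1ccccc1 | intermediate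
17 | [(5R,6R)-6-[(tert-butyldimethylsilyl)oxy]-5-hydroxycyclohexa-1,3-dien-1-yl]methyl benzoate | O=C(OCC1=CC=C[C@@H](O)[C@@H]1O[Si](C)(C)C(C)(C)C)c1ccccc1 | intermediate
18 | benzoyl chloride | O=C(Cl)c1ccccc1 | starting material
19 | [(5R,6R)-5-(benzoyloxy)-6-[(tert-butyldimethylsilyl)oxy]cyclohexa-1,3-dien-1-yl]methyl benzoate | O=C(OCC1=CC=C[C@@H](OC(=O)c2ccccc2)[C@@H]1O[Si](C)(C)C(C)(C)C)c1ccccc1 | intermediate
20 | [(5R,6R)-5-(benzoyloxy)-6-hydroxycyclohexa-1,3-dien-1-yl]methyl benzoate | O=C(OCC1=CC=C[C@@H](OC(=O)c2ccccc2)[C@@H]1O)c1ccccc1 | target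

Total step count: 12
Longest linear sequence: 12 steps (1 to 20)

Steps most likely to fail

Step 9. The gold-bound intermediate may be diverted before proton loss: cyclopropane retention, a 1,2-hydride shift from the silyloxy-bearing C5 or C6 with loss of a silyl group, or ionisation and aromatisation of the dienyl ether once formed. The fallback sets out from 15 and comes back at 16, making the C1=C2 bond by metathesis instead of the C2–C3 bond by cycloisomerisation. Sonogashira coupling of the terminal alkyne with vinyl bromide (Pd(PPh3)2Cl2, CuI, i-Pr2NH, THF, rt) should give the conjugated enyne (3R,4R)-3-[(tert-butyldimethylsilyl)oxy]-2-methylidene-4-[(triethylsilyl)oxy]oct-7-en-5-yn-1-yl benzoate F1. Cis-selective semireduction of its triple bond with Zn dust activated by Cu(OAc)2 and AgNO3 in aqueous MeOH should give the triene (3R,4R,5Z)-3-[(tert-butyldimethylsilyl)oxy]-2-methylidene-4-[(triethylsilyl)oxy]octa-5,7-dien-1-yl benzoate F2. Ring-closing metathesis between its terminal vinyl group and the 1,1-disubstituted alkene (second-generation Hoveyda–Grubbs catalyst, toluene, 60 °C) should then close ring A to 16; the only other closure would give a cyclobutene.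

Step 8. Methylenation may be slow at a ketone flanked by two oxygenated carbons, and the Lewis-acidic titanium reagent may strip the TES ether or promote enolisation. The fallback sets out from 11 and comes back at 15, installing the methylene before the benzoate. Wittig methylenation of the chloroketone (Ph3PCH3Br, KN(SiMe3)2, THF, −78 to 0 °C) should give the allyl chloride tert-butyl{[(3R,4R)-2-(chloromethyl)-4-[(triethylsilyl)oxy]hex-1-en-5-yn-3-yl]oxy}dimethylsilane F3. Allylic substitution with PhCO2Na (NaI cat., DMF, 50 °C) then gives 15, direct and allylic-transposed attack leading to the same product.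

Step 6. The carbenoid may add twice if the tetrahedral adduct collapses before the quench, or be consumed by the alkyne C–H. The fallback sets out from 9 and comes back at 11, replacing the lithium carbenoid by a stabilised ylide that is too weak a base to deprotonate the alkyne. Acylation of dimethylsulfoxonium methylide by the ester (Me3S(O)I, KOt-Bu, THF, rt to 50 °C) should give the β-keto sulfoxonium ylide (3S,4R)-3-[(tert-butyldimethylsilyl)oxy]-1-(dimethyloxo-λ6-sulfanylidene)-4-[(triethylsilyl)oxy]hex-5-yn-2-one F4. Protonation followed by chloride displacement of the sulfoxide leaving group (LiCl, MeSO3H 1 equiv, THF, 0 to 60 °C) should give 11.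

Further compounds
F1 | step 9 | (3R,4R)-3-[(tert-butyldimethylsilyl)oxy]-2-methylidene-4-[(triethylsilyl)oxy]oct-7-en-5-yn-1-yl benzoate | C=CC#C[C@@H](O[Si](CC)(CC)CC)[C@H](O[Si](C)(C)C(C)(C)C)C(=C)COC(=O)c1ccccc1
F2 | step 9 | (3R,4R,5Z)-3-[(tert-butyldimethylsilyl)oxy]-2-methylidene-4-[(triethylsilyl)oxy]octa-5,7-dien-1-yl benzoate | C=C/C=C\[C@@H](O[Si](CC)(CC)CC)[C@H](O[Si](C)(C)C(C)(C)C)C(=C)COC(=O)c1ccccc1
F3 | step 8 | tert-butyl{[(3R,4R)-2-(chloromethyl)-4-[(triethylsilyl)oxy]hex-1-en-5-yn-3-yl]oxy}dimethylsilane | ClCC(=C)[C@@H](O[Si](C)(C)C(C)(C)C)[C@H](O[Si](CC)(CC)CC)C#C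
F4 | step 6 | (3S,4R)-3-[(tert-butyldimethylsilyl)oxy]-1-(dimethyloxo-λ6-sulfanylidene)-4-[(triethylsilyl)oxy]hex-5-yn-2-one | CS(C)(=O)=CC(=O)[C@@H](O[Si](C)(C)C(C)(C)C)[C@H](O[Si](CC)(CC)CC)C#C
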